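The route rests on opening the pyran ring of the 2,2-dimethyl-2H-chromene at C4–C4a, which leads back to an aryl 1,1-dimethylpropargyl ether of ring A that already carries the complete (S)-1-arylethyl (Z)-enol ether side chain, with both hydroxyl groups silylated. Heating this ether starts a propargyl Claisen shift, enolisation, a [1,5]-hydrogen shift and an oxa-6π closure, so one neutral operation builds the acid-sensitive pyran last. The step exploits the fact that C4a of ring A is ortho to O1 and para to the C7 methoxy group, the open position for the shift, whereas C8 sits between two oxygens. The stereocentre comes from ketone hydrogenation, the Z geometry from an anti-carbomagnesiation.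

Key step: step 9

Remark on the reading of the target: the benzylic carbon C1' is S and the enol ether is Z (ether oxygen cis to CH2OH); ring A is the benzene ring of the chromene, ring C the methylphenol ring.

Remark on the design: the ring C phenol is carried as a triisopropylsilyl ether and the primary alcohol as a tert-butyldimethylsilyl ether, so that fluoride at 0 °C ends the synthesis. The ring A oxygen is alkylated once (step 4) and is not set free again, because a para-phenoxide next to the benzylic enol ether could expel it through a para-quinone methide. From step 6 on no acid is used and silica is pre-treated with Et3N.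

Step 1
Reactants: 1 2-bromo-5-methylphenol
Product: 2 (2-bromo-5-methylphenoxy)triisopropylsilane
Conditions: TIPSCl, imidazole, DMF, 25 °C
Reagents that add atoms: chlorotriisopropylsilane (TIPSCl), CC(C)[Si](Cl)(C(C)C)C(C)C
Why: Imidazole-promoted silylation of a phenol masks the acidic O–H for the Grignard step with a group that resists carbonate, methoxide and heat in later steps and leaves with fluoride at 0 °C at the end.

Step 2
Reactants: 2 (2-bromo-5-methylphenoxy)triisopropylsilane; 3 prop-2-yn-1-ol
Product: 6 (Z)-3-iodo-2-[4-methyl-2-(triisopropylsilyloxy)phenyl]prop-2-en-1-ol, via arylmagnesium bromide 4 (not isolated), via cyclic vinylmagnesium alkoxide 5 (not isolated)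
Conditions: Mg, LiCl, THF, 25 °C; then 3 (0.4 equiv), CuI (10 mol%), −10 → 25 °C; then I2, −78 → 0 °C; aq. NH4Cl
Reagents that add atoms: iodine, II
Why: This is a copper-catalysed anti-carbomagnesiation of a propargylic magnesium alkoxide, in which one equivalent of 4 removes the O–H proton and a second delivers the aryl group to C2 while magnesium ends on C3 inside the five-membered chelate 5, cis to CH2O and trans to the aryl ring, so that iodinolysis with retention should fix the Z iodoalkene.

Step 3
Reactants: 6 (Z)-3-iodo-2-[4-methyl-2-(triisopropylsilyloxy)phenyl]prop-2-en-1-ol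
Product: 7 tert-butyl{[(Z)-3-iodo-2-[4-methyl-2-(triisopropylsilyloxy)phenyl]prop-2-en-1-yl]oxy}dimethylsilane
Conditions: TBSCl, imidazole, CH2Cl2, 25 °C
Reagents that add atoms: tert-butylchlorodimethylsilane (TBSCl), CC(C)(C)[Si](C)(C)Cl
Why: Standard silyl ether formation blocks the primary allylic O–H, which would otherwise compete as a nucleophile in the copper-catalysed C–O coupling of step 6.

Step 4
Reactants: 8 1-(4-hydroxy-2-methoxyphenyl)ethanone; 9 propan-2-yl 2-bromo-2-methylpropanoate
Product: 10 propan-2-yl 2-(4-acetyl-3-methoxyphenoxy)-2-methylpropanoate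
Conditions: K2CO3, DMF, 90 °C
Reagents that add atoms: none
Why: Williamson-type O-alkylation of a para-acylphenoxide with a tertiary α-bromo ester (the fibrate ether synthesis) installs the O–CMe2–C unit of the later propargyl ether at the outset, so that no free para-phenol ever has to be generated beside the benzylic enol ether.

Step 5
Reactants: 10 propan-2-yl 2-(4-acetyl-3-methoxyphenoxy)-2-methylpropanoate
Product: 11 propan-2-yl 2-{4-[(1S)-1-hydroxyethyl]-3-methoxyphenoxy}-2-methylpropanoate
Conditions: H2 (8 atm), RuCl2[(R)-xylbinap][(R)-daipen] (0.1 mol%), KOtBu (2 mol%), i-PrOH, 25 °C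
Reagents that add atoms: none
Why: In this Noyori asymmetric hydrogenation of an aryl methyl ketone the (R)-XylBINAP/(R)-DAIPEN ruthenium hydride should deliver hydrogen to the Re face of the carbonyl through its outer-sphere transition state and so set the S carbinol, while the basic medium spares the acid-labile electron-rich benzylic alcohol and isopropanol cannot scramble the isopropyl ester.

Step 6
Reactants: 11 propan-2-yl 2-{4-[(1S)-1-hydroxyethyl]-3-methoxyphenoxy}-2-methylpropanoate; 7 tert-butyl{[(Z)-3-iodo-2-[4-methyl-2-(triisopropylsilyloxy)phenyl]prop-2-en-1-yl]oxy}dimethylsilane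
Product: 12 propan-2-yl 2-{4-[(1S)-1-{[(Z)-3-(tert-butyldimethylsilyloxy)-2-[4-methyl-2-(triisopropylsilyloxy)phenyl]prop-1-en-1-yl]oxy}ethyl]-3-methoxyphenoxy}-2-methylpropanoate
Conditions: CuI (10 mol%), 3,4,7,8-tetramethyl-1,10-phenanthroline (20 mol%), Cs2CO3, toluene, 80 °C
Reagents that add atoms: none
Why: Ullmann-type copper-catalysed C–O cross-coupling of an alkenyl iodide with an aliphatic alcohol replaces iodine by oxygen with retention of alkene geometry (hence Z) and does not touch the C–O bond of the carbinol, so the S centre should be carried over unchanged.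

Step 7
Reactants: 12 propan-2-yl 2-{4-[(1S)-1-{[(Z)-3-(tert-butyldimethylsilyloxy)-2-[4-methyl-2-(triisopropylsilyloxy)phenyl]prop-1-en-1-yl]oxy}ethyl]-3-methoxyphenoxy}-2-methylpropanoate
Product: 13 2-{4-[(1S)-1-{[(Z)-3-(tert-butyldimethylsilyloxy)-2-[4-methyl-2-(triisopropylsilyloxy)phenyl]prop-1-en-1-yl]oxy}ethyl]-3-methoxyphenoxy}-2-methylpropanal
Conditions: i-Bu2AlH, CH2Cl2, −78 °C; aq. potassium sodium tartrate
Reagents that add atoms: none
Why: Partial reduction of an ester with i-Bu2AlH should stop at the aldehyde because the α-aryloxy ester forms a chelated aluminium hemiacetal at −78 °C that collapses only on work-up, and the silyl ethers, the enol ether and the benzylic ether are inert to the hydride at this temperature.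

Step 8
Reactants: 13 2-{4-[(1S)-1-{[(Z)-3-(tert-butyldimethylsilyloxy)-2-[4-methyl-2-(triisopropylsilyloxy)phenyl]prop-1-en-1-yl]oxy}ethyl]-3-methoxyphenoxy}-2-methylpropanal
Product: 14 tert-butyl{[(Z)-3-{(1S)-1-[2-methoxy-4-(2-methylbut-3-yn-2-yloxy)phenyl]ethoxy}-2-[4-methyl-2-(triisopropylsilyloxy)phenyl]prop-2-en-1-yl]oxy}dimethylsilane
Conditions: dimethyl (1-diazo-2-oxopropyl)phosphonate, K2CO3, MeOH/THF, 0 → 25 °C
Reagents that add atoms: dimethyl (1-diazo-2-oxopropyl)phosphonate, COP(=O)(OC)C(=[N+]=[N-])C(C)=O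
Why: In this Seyferth–Gilbert homologation (Ohira–Bestmann variant) methoxide unmasks the diazomethylphosphonate anion, which adds to the non-enolisable aldehyde, and loss of phosphate and N2 followed by a 1,2-hydrogen shift of the alkylidene carbene should give the terminal alkyne under mild basic conditions that both silyl ethers and both ether linkages tolerate.

Step 9
Reactants: 14 tert-butyl{[(Z)-3-{(1S)-1-[2-methoxy-4-(2-methylbut-3-yn-2-yloxy)phenyl]ethoxy}-2-[4-methyl-2-(triisopropylsilyloxy)phenyl]prop-2-en-1-yl]oxy}dimethylsilane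
Product: 18 tert-butyl{[(Z)-3-[(1S)-1-(7-methoxy-2,2-dimethyl-2H-chromen-6-yl)ethoxy]-2-[4-methyl-2-(triisopropylsilyloxy)phenyl]prop-2-en-1-yl]oxy}dimethylsilane, via allenyl cyclohexadienone 15 (not isolated), via ortho-allenylphenol 16 (not isolated), via ortho-quinone methide 17 (not isolated)
Conditions: PhNEt2 (degassed), 140 °C, argon
Reagents that add atoms: none
Why: Heat drives an aromatic propargyl Claisen rearrangement, a concerted [3,3] shift that breaks O–CMe2 and joins the alkyne terminus to the ring A carbon para to the methoxy group (the C4–C4a bond), and the allenyl dienone 15 enolises to the ortho-allenylphenol 16. A [1,5]-hydrogen shift from the phenolic O–H to the central allene carbon gives the Z ortho-quinone methide 17, in which the new diene arm lies next to the carbonyl oxygen. The pyran ring then closes by a thermal disrotatory oxa-6π electrocyclisation that re-forms the O1–C2 bond and restores aromaticity; this is the known thermal conversion of aryl 1,1-dimethylpropargyl ethers into 2,2-dimethyl-2H-chromenes. No stereocentre is created, and the S centre and the Z enol ether are spectators because the medium holds no acid, strong base or metal and the temperature is kept at 140 °C, the low end of the range in which such ethers rearrange, to spare the weak benzylic C–O bond. The step needs site selectivity for C4a over C8, and the substrate secures it because C8 lies between two oxygen-bearing carbons and the C6 side chain turns the methoxy methyl group toward C8, leaving the position para to OCH3 open. The aniline solvent buffers traces of acid and is removed by chromatography on Et3N-treated silica, not by an acid wash.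

Step 10
Reactants: 18 tert-butyl{[(Z)-3-[(1S)-1-(7-methoxy-2,2-dimethyl-2H-chromen-6-yl)ethoxy]-2-[4-methyl-2-(triisopropylsilyloxy)phenyl]prop-2-en-1-yl]oxy}dimethylsilane
Product: 19 (Z)-2-(2-hydroxy-4-methylphenyl)-3-[(1S)-1-(7-methoxy-2,2-dimethyl-2H-chromen-6-yl)ethoxy]prop-2-en-1-ol
Conditions: Bu4NF, THF, 0 °C; pH 7 phosphate buffer
Reagents that add atoms: none
Why: Fluoride-induced desilylation should cleave the aryl triisopropylsilyl ether and the primary tert-butyldimethylsilyl ether in one basic, acid-free operation that leaves the enol ether, the benzylic ether and the chromene untouched and gives the target.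

Compound list
1 | 2-bromo-5-methylphenol | Cc1ccc(Br)c(O)c1 | starting material
2 | (2-bromo-5-methylphenoxy)triisopropylsilane | Cc1ccc(Br)c(O[Si](C(C)C)(C(C)C)C(C)C)c1 | intermediate
3 | prop-2-yn-1-ol (propargyl alcohol) | C#CCO | starting material
4 | [4-methyl-2-(triisopropylsilyloxy)phenyl]magnesium bromide | Cc1ccc([Mg]Br)c(O[Si](C(C)C)(C(C)C)C(C)C)c1 | intermediate
5 | 4-[4-methyl-2-(triisopropylsilyloxy)phenyl]-2,5-dihydro-1,2-oxamagnesole (cyclic vinylmagnesium alkoxide, drawn as the monomer) | Cc1ccc(C2=C[Mg]OC2)c(O[Si](C(C)C)(C(C)C)C(C)C)c1 | intermediate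
6 | (Z)-3-iodo-2-[4-methyl-2-(triisopropylsilyloxy)phenyl]prop-2-en-1-ol | I/C=C(\CO)c1ccc(C)cc1O[Si](C(C)C)(C(C)C)C(C)C | intermediate
7 | tert-butyl{[(Z)-3-iodo-2-[4-methyl-2-(triisopropylsilyloxy)phenyl]prop-2-en-1-yl]oxy}dimethylsilane | I/C=C(\CO[Si](C)(C)C(C)(C)C)c1ccc(C)cc1O[Si](C(C)C)(C(C)C)C(C)C | intermediate
8 | 1-(4-hydroxy-2-methoxyphenyl)ethanone | COc1cc(O)ccc1C(C)=O | starting material
9 | propan-2-yl 2-bromo-2-methylpropanoate | CC(C)OC(=O)C(C)(C)Br | starting material
10 | propan-2-yl 2-(4-acetyl-3-methoxyphenoxy)-2-methylpropanoate | COc1cc(OC(C)(C)C(=O)OC(C)C)ccc1C(C)=O | intermediate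
11 | propan-2-yl 2-{4-[(1S)-1-hydroxyethyl]-3-methoxyphenoxy}-2-methylpropanoate | COc1cc(OC(C)(C)C(=O)OC(C)C)ccc1[C@H](C)O | intermediate
12 | propan-2-yl 2-{4-[(1S)-1-{[(Z)-3-(tert-butyldimethylsilyloxy)-2-[4-methyl-2-(triisopropylsilyloxy)phenyl]prop-1-en-1-yl]oxy}ethyl]-3-methoxyphenoxy}-2-methylpropanoate | COc1cc(OC(C)(C)C(=O)OC(C)C)ccc1[C@H](C)O/C=C(\CO[Si](C)(C)C(C)(C)C)c1ccc(C)cc1O[Si](C(C)C)(C(C)C)C(C)C | intermediate
13 | 2-{4-[(1S)-1-{[(Z)-3-(tert-butyldimethylsilyloxy)-2-[4-methyl-2-(triisopropylsilyloxy)phenyl]prop-1-en-1-yl]oxy}ethyl]-3-methoxyphenoxy}-2-methylpropanal | COc1cc(OC(C)(C)C=O)ccc1[C@H](C)O/C=C(\CO[Si](C)(C)C(C)(C)C)c1ccc(C)cc1O[Si](C(C)C)(C(C)C)C(C)C | intermediate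
14 | tert-butyl{[(Z)-3-{(1S)-1-[2-methoxy-4-(2-methylbut-3-yn-2-yloxy)phenyl]ethoxy}-2-[4-methyl-2-(triisopropylsilyloxy)phenyl]prop-2-en-1-yl]oxy}dimethylsilane (the aryl 1,1-dimethylpropargyl ether) | COc1cc(OC(C)(C)C#C)ccc1[C@H](C)O/C=C(\CO[Si](C)(C)C(C)(C)C)c1ccc(C)cc1O[Si](C(C)C)(C(C)C)C(C)C | intermediate
15 | 4-[(1S)-1-{[(Z)-3-(tert-butyldimethylsilyloxy)-2-[4-methyl-2-(triisopropylsilyloxy)phenyl]prop-1-en-1-yl]oxy}ethyl]-3-methoxy-6-(3-methylbuta-1,2-dien-1-yl)cyclohexa-2,4-dien-1-one (both C6 epimers) | COC1=CC(=O)C(C=C=C(C)C)C=C1[C@H](C)O/C=C(\CO[Si](C)(C)C(C)(C)C)c1ccc(C)cc1O[Si](C(C)C)(C(C)C)C(C)C | intermediate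
16 | 4-[(1S)-1-{[(Z)-3-(tert-butyldimethylsilyloxy)-2-[4-methyl-2-(triisopropylsilyloxy)phenyl]prop-1-en-1-yl]oxy}ethyl]-5-methoxy-2-(3-methylbuta-1,2-dien-1-yl)phenol | COc1cc(O)c(C=C=C(C)C)cc1[C@H](C)O/C=C(\CO[Si](C)(C)C(C)(C)C)c1ccc(C)cc1O[Si](C(C)C)(C(C)C)C(C)C | intermediate
17 | (6Z)-4-[(1S)-1-{[(Z)-3-(tert-butyldimethylsilyloxy)-2-[4-methyl-2-(triisopropylsilyloxy)phenyl]prop-1-en-1-yl]oxy}ethyl]-3-methoxy-6-(3-methylbut-2-en-1-ylidene)cyclohexa-2,4-dien-1-one | COC1=CC(=O)/C(=C\C=C(C)C)C=C1[C@H](C)O/C=C(\CO[Si](C)(C)C(C)(C)C)c1ccc(C)cc1O[Si](C(C)C)(C(C)C)C(C)C | intermediate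
18 | tert-butyl{[(Z)-3-[(1S)-1-(7-methoxy-2,2-dimethyl-2H-chromen-6-yl)ethoxy]-2-[4-methyl-2-(triisopropylsilyloxy)phenyl]prop-2-en-1-yl]oxy}dimethylsilane (bis-silylated target) | COc1cc2OC(C)(C)C=Cc2cc1[C@H](C)O/C=C(\CO[Si](C)(C)C(C)(C)C)c1ccc(C)cc1O[Si](C(C)C)(C(C)C)C(C)C | intermediate
19 | (Z)-2-(2-hydroxy-4-methylphenyl)-3-[(1S)-1-(7-methoxy-2,2-dimethyl-2H-chromen-6-yl)ethoxy]prop-2-en-1-ol (CNP0279099.1) | COc1cc2c(cc1[C@H](C)O/C=C(\CO)c1ccc(C)cc1O)C=CC(C)(C)O2 | target

Total step count: 10.
Longest linear sequence: 8 steps (steps 1, 2, 3, 6, 7, 8, 9, 10).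

Steps most likely to fail

1. Step 9 (key step). Process at risk: part of the [3,3] shift may go to the ring carbon between the two oxygens, and the weak benzylic C–O bond of the enol ether may break thermally (homolysis, [1,3] shift, or 1,6-elimination at the fleeting para-phenol stage) before the cascade is complete. Fallback: the pyran would be closed on a robust ketone before the fragile ether exists. Setting out from 8, copper-catalysed O-alkylation with 3-chloro-3-methylbut-1-yne (DBU, CuCl2·2H2O 1 mol%, MeCN, 0 °C) would give 1-[2-methoxy-4-(2-methylbut-3-yn-2-yloxy)phenyl]ethanone F1. Heating in PhNEt2 at 180 °C would run the same cascade through the allenyl dienone F2, the ortho-allenylphenol F3 and the ortho-quinone methide F4 to 1-(7-methoxy-2,2-dimethyl-2H-chromen-6-yl)ethanone F5, from which any angular isomer can be removed at this early, achiral stage. Hydrogenation under the conditions of step 5 would give (1S)-1-(7-methoxy-2,2-dimethyl-2H-chromen-6-yl)ethanol F6, the chromene C=C bond being inert to the ruthenium hydride. CuI-catalysed coupling of F6 with 7 under the conditions of step 6 comes back to the route at 18.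

2. Step 6. Process at risk: C–O bond formation between a hindered secondary alkoxide and a trisubstituted iodoalkene may be slow, so that reduction of the iodide by β-hydride transfer from the copper alkoxide, which oxidises the alcohol, takes over. Fallback: the polarity of the alkene partner is reversed. Setting out from 7, Miyaura borylation (B2pin2, PdCl2(PPh3)2, PPh3, KOPh, toluene, 50 °C) would give with retention the (Z)-alkenyl pinacol boronate F7. Oxidative Chan–Lam coupling of F7 with 11 (Cu(OAc)2, Et3N, 4 Å molecular sieves, CH2Cl2, air, 25 °C; 11 in excess, the surplus recovered) comes back to the route at 12.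

3. Step 7. Process at risk: over-reduction of the aluminium hemiacetal, or Lewis-acid-assisted ionisation of the benzylic ether by the aluminium reagent. Fallback: reduction and oxidation are separated. Setting out from 12, LiAlH4 (THF, −20 → 0 °C), a non-acidic aluminate, would reduce the ester fully to the primary alcohol F8. Parikh–Doering oxidation of this neopentyl-type alcohol (SO3·pyridine, DMSO, i-Pr2NEt, CH2Cl2, 0 °C) comes back to the route at 13.

Further compounds
F1 | step 9 | 1-[2-methoxy-4-(2-methylbut-3-yn-2-yloxy)phenyl]ethanone | COc1cc(OC(C)(C)C#C)ccc1C(C)=O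
F2 | step 9 | 4-acetyl-3-methoxy-6-(3-methylbuta-1,2-dien-1-yl)cyclohexa-2,4-dien-1-one (allenyl dienone) | COC1=CC(=O)C(C=C=C(C)C)C=C1C(C)=O
F3 | step 9 | 1-[4-hydroxy-2-methoxy-5-(3-methylbuta-1,2-dien-1-yl)phenyl]ethanone (ortho-allenylphenol) | COc1cc(O)c(C=C=C(C)C)cc1C(C)=O
F4 | step 9 | (6Z)-4-acetyl-3-methoxy-6-(3-methylbut-2-en-1-ylidene)cyclohexa-2,4-dien-1-one (ortho-quinone methide) | COC1=CC(=O)/C(=C\C=C(C)C)C=C1C(C)=O
F5 | step 9 | 1-(7-methoxy-2,2-dimethyl-2H-chromen-6-yl)ethanone | COc1cc2OC(C)(C)C=Cc2cc1C(C)=O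
F6 | step 9 | (1S)-1-(7-methoxy-2,2-dimethyl-2H-chromen-6-yl)ethanol | COc1cc2OC(C)(C)C=Cc2cc1[C@H](C)O
F7 | step 6 | tert-butyldimethyl{[(Z)-2-[4-methyl-2-(triisopropylsilyloxy)phenyl]-3-(4,4,5,5-tetramethyl-1,3,2-dioxaborolan-2-yl)prop-2-en-1-yl]oxy}silane | CC1(C)OB(OC1(C)C)/C=C(\CO[Si](C)(C)C(C)(C)C)c1ccc(C)cc1O[Si](C(C)C)(C(C)C)C(C)C
F8 | step 7 | 2-{4-[(1S)-1-{[(Z)-3-(tert-butyldimethylsilyloxy)-2-[4-methyl-2-(triisopropylsilyloxy)phenyl]prop-1-en-1-yl]oxy}ethyl]-3-methoxyphenoxy}-2-methylpropan-1-ol | COc1cc(OC(C)(C)CO)ccc1[C@H](C)O/C=C(\CO[Si](C)(C)C(C)(C)C)c1ccc(C)cc1O[Si](C(C)C)(C(C)C)C(C)C
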